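Assumption: compounds 1, 4, 6 and 7 are taken as purchasable (4 as its THF solution). Locants: ring A is C1' (acyl-bearing carbon) to C6', the chain is C1 (C=O), C2 (carbinol), C3 (CH2), and ring B is the 4-hydroxyphenyl ring. The target is (S) at C2.

Compound numbers: 1 (S)-4-hydroxyphenyllactic acid; 2 its Weinreb amide; 3 bis-TBS ether of 2; 4 ethynylmagnesium bromide; 5 ynone; 6 5-methylhex-4-enoic acid; 7 1,1-dimethoxyethene; 8 acid chloride of 6; 9 acylketene acetal; 10 silyloxydiene; 11 cycloadduct; 12 aryl trimethylsilyl ether; 13 bis-TBS ether of the target; 14 Lespeflorin C3.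

## The problem

Lespeflorin C3 (14) is an α-hydroxydihydrochalcone: ring A is joined to ring B through a C1 ketone, a C2 carbinol and a C3 methylene. Ring A is 1,2,4,5-tetrasubstituted, with the acyl group on C1', OMe on C2', free OH on C4', prenyl on C5', and hydrogen on C3' and C6'. In a 2,4-dioxygenated aryl ketone the chelated C2' oxygen is the one that resists alkylation, so the 2'-OMe/4'-OH pattern runs against the natural reactivity. Electrophilic prenylation of such a ring also has C3' (between the oxygens) and the phenol oxygen as competing sites. The only stereocenter, C2 (S), carries OH and sits α to an aryl ketone. No second stereocenter can control it, so it must come from the chiral pool or a reagent, and base can destroy it by enolization or by enediol shift to the 1-hydroxy-2-oxo isomer. The prenyl alkene next to the free C4' phenol closes to a 2,2-dimethylchroman under strong acid, is reduced by H2 over palladium metal and is attacked by electrophilic oxidants, which rules out benzyl ethers, late epoxidation or dihydroxylation, and acid-labile acetals. The feature that opens the route: the four contiguous ring atoms C2'(OMe)–C3'(H)–C4'(OH)–C5'(prenyl) have the oxidation pattern of a γ-prenylated acetoacetate, that is, a 1,1,3-trioxygenated butadiene. The remaining pair C1'(acyl)–C6'(H) is a terminal ynone, so donor and acceptor alternate around ring A as a polarity-matched [4+2] cycloaddition requires.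

## Retrosynthesis

14 to 13. Two O–Si bonds are cut. The C2 hydroxyl and the ring B phenol must be masked while a Grignard reagent and a ketene acetal are in the flask. Silyl ethers are chosen because their removal needs neither hydrogenation nor strong acid, both of which the prenyl group forbids. The forward step must free both oxygens without enolizing C2.

13 to 5 and 10 (through 12 and 11). Ring A is cut at C1'–C2' and C5'–C6', with methanol added back across C2'/C5'. Against the neighbouring cut at C1'–C1 (aryl–carbonyl), this cut does not leave a tetrasubstituted arene to be made by substitution chemistry. Connectivity fixes the position of OMe, OH, prenyl and both ring hydrogens, and the aryl ketone comes with the ring. Ynone 5 holds one arene and the stereocenter, and diene 10 is acyclic and achiral. The forward reaction must join C4 of 10 to the terminal alkyne carbon of 5 and the acetal carbon to the internal one, then aromatize by loss of one methanol. It must leave the C2 stereocenter, the prenyl alkene and both TBS ethers alone.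

5 to 3 and 4, then 3 to 2 to 1. The C1–C(alkyne) bond is cut to Weinreb amide 3 and ethynylmagnesium bromide 4. Amide 3 goes back through diol 2 to (S)-4-hydroxyphenyllactic acid 1, which already holds C2 with the correct configuration, C3 and ring B. Buying the stereocenter is preferred to making it because the carbinol is not touched by any later bond formation. The forward steps must acylate the alkyne once only and must not epimerize the α-silyloxy carbonyl compounds.

10 to 9, then 9 to 8 and 7, and 8 to 6. The O–Si bond of 10 is cut to acylketene acetal 9, whose only enolizable position is the future C5'. The C2–C3 bond of 9 is cut to acid chloride 8 (from acid 6) and 1,1-dimethoxyethene 7. Acid 6 brings the C4' carbon with its oxygen, C5' and the complete prenyl chain. Acetal 7 brings C2', C3' and the methoxy group. Forward, a C-acylation of a ketene acetal and a soft enolization are asked for.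

## Roads not taken

Alternative 1: the C1'–C1 bond, the cut most chemists would draw first. Bromoarene A1 would be lithiated and added to Weinreb amide 3 to give ketone A2, followed by deprotection. The acylation itself is reliable. The weakness is A1: it has to be made from a resorcinol monoether by bromination, C-prenylation and protection. Each of those steps has a regiochemical alternative (C3' against C5', oxygen against carbon), and the oxygens need a protecting group whose removal tolerates the prenyl group. Three to four steps are spent on A1 that build no complexity, and the convergent step only joins two finished halves. The chosen plan makes ring A and the aryl ketone in one operation, with the substituent pattern fixed by connectivity. The logic of Alternative 1 is kept as the fallback for the key step.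

Alternative 2: the C2–O bond, made last on achiral ketone A3. Its silyl enol ether A4 would undergo OsO4-catalysed asymmetric dihydroxylation (or a Rubottom-type oxidation with a chiral oxidant) to the α-hydroxy ketone. The prenyl group is itself an electron-rich trisubstituted alkene and a good substrate for the same oxidant, so chemoselectivity is not secured by the structure. The enol ether geometry would have to be controlled, and the configuration at C2 would rest on facial selectivity instead of a purchased stereocenter. Ketone A3 also needs the same tetrasubstituted ring A as Alternative 1, plus a chain extension and a conjugate reduction that must spare the prenyl group. The route is longer and less secure at every stage.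

Alternative 3: another ring A construction, cut at C3'–C4', C1'–C2' and C4'–C5'. Photochemical Wolff rearrangement of diazo diketone A5 would give acyl(vinyl)ketene A6, and a terminal alkoxyacetylene would add by [2+2] cycloaddition, four-electron ring opening and six-electron closure to the phenol. In A5 two different groups can migrate to the carbene carbon. A6 is an α-oxoketene, which reacts with ynol ethers as an oxa-diene to give 4-pyranones rather than cyclobutenones. The stereocenter would sit next to a diazo-1,3-dicarbonyl unit under irradiation. The chosen Diels–Alder reaction uses two ground-state partners of matched polarity and has a close known counterpart.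

Key step: step 6

## Steps

Step 1
Reactants: 1 (2S)-2-hydroxy-3-(4-hydroxyphenyl)propanoic acid
Product: 2 (2S)-2-hydroxy-3-(4-hydroxyphenyl)-N-methoxy-N-methylpropanamide
Conditions: MeNH(OMe)·HCl, EDC·HCl, HOBt, N-methylmorpholine, DMF, 0 °C to rt
Reagents that add atoms: N,O-dimethylhydroxylamine hydrochloride, CNOC.Cl
Why: Carbodiimide amide coupling through the HOBt active ester; the amine outcompetes the phenol and the secondary alcohol as nucleophile, and an α-hydroxy acid cannot form an oxazolone, so C2 should keep its (S) configuration.

Step 2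
Reactants: 2 (2S)-2-hydroxy-3-(4-hydroxyphenyl)-N-methoxy-N-methylpropanamide
Product: 3 (2S)-2-[tert-butyl(dimethyl)silyl]oxy-3-[4-[tert-butyl(dimethyl)silyl]oxyphenyl]-N-methoxy-N-methylpropanamide
Conditions: TBSCl, imidazole, DMF, rt
Reagents that add atoms: tert-butyldimethylsilyl chloride (TBSCl), CC(C)(C)[Si](C)(C)Cl
Why: Standard imidazole-promoted silylation of a phenol and a secondary alcohol; both acidic OH groups are masked before the Grignard reagent and the ketene acetal diene are used, and the stereocenter is not involved.

Step 3
Reactants: 3 (2S)-2-[tert-butyl(dimethyl)silyl]oxy-3-[4-[tert-butyl(dimethyl)silyl]oxyphenyl]-N-methoxy-N-methylpropanamide; 4 ethynylmagnesium bromide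
Product: 5 (4S)-4-[tert-butyl(dimethyl)silyl]oxy-5-[4-[tert-butyl(dimethyl)silyl]oxyphenyl]pent-1-yn-3-one
Conditions: THF, 0 °C; inverse quench into cold 1 M aq. HCl/Et2O
Reagents that add atoms: none
Why: Weinreb ketone synthesis: the chelated tetrahedral magnesium adduct prevents a second addition and collapses only on the acidic quench, which also protonates the liberated N,O-dimethylhydroxylamine so that it cannot add to the ynone; α-silyloxy Weinreb amides are expected to pass without epimerization.

Step 4
Reactants: 6 5-methylhex-4-enoic acid; 7 1,1-dimethoxyethene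
Product: 9 1,1-dimethoxy-7-methylocta-1,6-dien-3-one, via 5-methylhex-4-enoyl chloride 8 (not isolated)
Conditions: (COCl)2, cat. DMF, CH2Cl2, 0 °C to rt; evaporate; then 7, pyridine, Et2O, 0 °C to rt; NaHCO3 work-up
Reagents that add atoms: oxalyl chloride, O=C(Cl)C(Cl)=O (supplies the chlorine of 8; none of its atoms remains in 9)
Why: Acid chloride formation followed by C-acylation of the nucleophilic ketene acetal (McElvain-type acylation); pyridine removes the proton from the dimethoxycarbenium intermediate before chloride can demethylate it, which should give the push-pull acylketene acetal.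

Step 5
Reactants: 9 1,1-dimethoxy-7-methylocta-1,6-dien-3-one
Product: 10 (3Z)-1,1-dimethoxy-7-methyl-3-(trimethylsilyloxy)octa-1,3,6-triene
Conditions: TMSOTf, Et3N, Et2O, 0 °C; pentane extraction without aqueous work-up, used crude
Reagents that add atoms: trimethylsilyl trifluoromethanesulfonate (TMSOTf), C[Si](C)(C)OS(=O)(=O)C(F)(F)F
Why: Soft enolization as used for Danishefsky- and Brassard-type dienes: O-silylation of the vinylogous carbonate carbonyl and deprotonation at C4, the only enolizable position; the (Z)-enol ether is expected to predominate, and the geometry is erased in step 6 in any case.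

Step 6
Reactants: 5 (4S)-4-[tert-butyl(dimethyl)silyl]oxy-5-[4-[tert-butyl(dimethyl)silyl]oxyphenyl]pent-1-yn-3-one; 10 (3Z)-1,1-dimethoxy-7-methyl-3-(trimethylsilyloxy)octa-1,3,6-triene
Product: 13 (2S)-2-[tert-butyl(dimethyl)silyl]oxy-3-[4-[tert-butyl(dimethyl)silyl]oxyphenyl]-1-[4-hydroxy-2-methoxy-5-(3-methylbut-2-enyl)phenyl]propan-1-one, via cyclohexa-1,4-diene cycloadduct 11 (not isolated), via aryl trimethylsilyl ether 12 (not isolated)
Conditions: PhMe, rt to 60 °C; then 0.5 M aq. HCl, THF, 0 °C
Reagents that add atoms: none
Why: Normal-demand Diels–Alder reaction of the doubly donor-activated diene 10 with the acceptor alkyne of 5, probably asynchronous with the C4–C(terminal alkyne) bond leading; the closest known reaction type is the cycloaddition–aromatization of 1,1-dialkoxy-3-silyloxybuta-1,3-dienes with propiolates and ynones to 4-hydroxy-2-alkoxyaryl carbonyl compounds. Ring A is closed as a six-membered carbocycle by [4+2] cycloaddition (a 6-endo closure of the zwitterion if the reaction is stepwise), which forms C1'–C2' and C5'–C6'. In 11 the C5'–H is doubly allylic and vinylogously α to the ketone, so 1,4-elimination of methanol from the C2' ketal should follow, driven by aromatization, and leaves one OMe on C2'. No new stereocenter survives: the sp3 C5' of 11 is erased, and C2 (S) is a spectator under neutral, base-free conditions. The selectivity needed is regiochemical: the largest HOMO coefficient of 10 lies on C4 (pushed by the C1 acetal oxygens and by the C3 silyloxy group) and the largest LUMO coefficient of 5 on the terminal alkyne carbon, so the prenyl-bearing carbon ends next to C6'–H and the acetal carbon next to the acyl carbon. Chemoselectivity follows from the substrate: the isolated trisubstituted prenyl alkene is inert, and without a Lewis acid the ketone C=O does not compete as heterodienophile. The (Z)-enol ether keeps the side chain outside the s-cis diene, and any (E)-isomer can still reach 11 by the stepwise path. Cold dilute acid then cleaves only the aryl O–SiMe3 bond of 12 and leaves both TBS ethers.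

Step 7
Reactants: 13 (2S)-2-[tert-butyl(dimethyl)silyl]oxy-3-[4-[tert-butyl(dimethyl)silyl]oxyphenyl]-1-[4-hydroxy-2-methoxy-5-(3-methylbut-2-enyl)phenyl]propan-1-one
Product: 14 Lespeflorin C3, (2S)-2-hydroxy-1-[4-hydroxy-2-methoxy-5-(3-methylbut-2-enyl)phenyl]-3-(4-hydroxyphenyl)propan-1-one
Conditions: TBAF, AcOH (1:1), THF, 0 °C to rt
Reagents that add atoms: none
Why: Fluoride-mediated desilylation of the aryl and the α-keto secondary TBS ethers; the acetic acid buffer keeps the medium near neutral so that C2 should not enolize, and the absence of strong acid avoids chroman formation from the prenyl phenol.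

## Compound list

1 | (2S)-2-hydroxy-3-(4-hydroxyphenyl)propanoic acid | O=C(O)[C@@H](O)Cc1ccc(O)cc1 | starting material
2 | (2S)-2-hydroxy-3-(4-hydroxyphenyl)-N-methoxy-N-methylpropanamide | CON(C)C(=O)[C@@H](O)Cc1ccc(O)cc1 | intermediate
3 | (2S)-2-[tert-butyl(dimethyl)silyl]oxy-3-[4-[tert-butyl(dimethyl)silyl]oxyphenyl]-N-methoxy-N-methylpropanamide | CON(C)C(=O)[C@@H](O[Si](C)(C)C(C)(C)C)Cc1ccc(O[Si](C)(C)C(C)(C)C)cc1 | intermediate
4 | ethynylmagnesium bromide | C#C[Mg]Br | starting material
5 | (4S)-4-[tert-butyl(dimethyl)silyl]oxy-5-[4-[tert-butyl(dimethyl)silyl]oxyphenyl]pent-1-yn-3-one | C#CC(=O)[C@@H](O[Si](C)(C)C(C)(C)C)Cc1ccc(O[Si](C)(C)C(C)(C)C)cc1 | intermediate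
6 | 5-methylhex-4-enoic acid | CC(C)=CCCC(=O)O | starting material
7 | 1,1-dimethoxyethene | COC(=C)OC | starting material
8 | 5-methylhex-4-enoyl chloride | CC(C)=CCCC(=O)Cl | intermediate
9 | 1,1-dimethoxy-7-methylocta-1,6-dien-3-one | CC(C)=CCCC(=O)C=C(OC)OC | intermediate
10 | (3Z)-1,1-dimethoxy-7-methyl-3-(trimethylsilyloxy)octa-1,3,6-triene | COC(OC)=C/C(O[Si](C)(C)C)=C/CC=C(C)C | intermediate
11 | (2S)-2-[tert-butyl(dimethyl)silyl]oxy-3-[4-[tert-butyl(dimethyl)silyl]oxyphenyl]-1-[6,6-dimethoxy-3-(3-methylbut-2-enyl)-4-(trimethylsilyloxy)cyclohexa-1,4-dien-1-yl]propan-1-one (both configurations at ring C3) | COC1(OC)C=C(O[Si](C)(C)C)C(CC=C(C)C)C=C1C(=O)[C@@H](O[Si](C)(C)C(C)(C)C)Cc1ccc(O[Si](C)(C)C(C)(C)C)cc1 | intermediate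
12 | (2S)-2-[tert-butyl(dimethyl)silyl]oxy-3-[4-[tert-butyl(dimethyl)silyl]oxyphenyl]-1-[2-methoxy-5-(3-methylbut-2-enyl)-4-(trimethylsilyloxy)phenyl]propan-1-one | COc1cc(O[Si](C)(C)C)c(CC=C(C)C)cc1C(=O)[C@@H](O[Si](C)(C)C(C)(C)C)Cc1ccc(O[Si](C)(C)C(C)(C)C)cc1 | intermediate
13 | (2S)-2-[tert-butyl(dimethyl)silyl]oxy-3-[4-[tert-butyl(dimethyl)silyl]oxyphenyl]-1-[4-hydroxy-2-methoxy-5-(3-methylbut-2-enyl)phenyl]propan-1-one | COc1cc(O)c(CC=C(C)C)cc1C(=O)[C@@H](O[Si](C)(C)C(C)(C)C)Cc1ccc(O[Si](C)(C)C(C)(C)C)cc1 | intermediate
14 | Lespeflorin C3, (2S)-2-hydroxy-1-[4-hydroxy-2-methoxy-5-(3-methylbut-2-enyl)phenyl]-3-(4-hydroxyphenyl)propan-1-one | COc1cc(O)c(CC=C(C)C)cc1C(=O)[C@@H](O)Cc1ccc(O)cc1 | target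

## Step count and least certain steps

Total: 7 steps. Longest linear sequence: 5 steps (1, 2, 3, 6, 7 from compound 1); the diene branch (steps 4 and 5) joins at step 6.

Step 6 (key step). The substituent on the diene terminus slows the cycloaddition, so three processes can overtake it: hydrolytic or thermal loss of the ketene acetal diene, conjugate addition to the ynone without ring closure, and oligomerization of the ynone. A basic zwitterionic intermediate could also epimerize C2 of the ynone. Fallback: the aryl–carbonyl disconnection with known chemistry, setting out from 3 and returning at 14. Commercial 4-bromo-3-methoxyphenol would be C-prenylated at the free ortho position as its sodium phenoxide (NaH, prenyl bromide, toluene) to give 4-bromo-5-methoxy-2-(3-methylbut-2-enyl)phenol F1. Silylation (TBSCl, imidazole) would give tert-butyl-[4-bromo-5-methoxy-2-(3-methylbut-2-enyl)phenoxy]dimethylsilane F2. Bromine–lithium exchange (n-BuLi, THF, −78 °C) and addition to Weinreb amide 3 would give (2S)-2-[tert-butyl(dimethyl)silyl]oxy-3-[4-[tert-butyl(dimethyl)silyl]oxyphenyl]-1-[4-[tert-butyl(dimethyl)silyl]oxy-2-methoxy-5-(3-methylbut-2-enyl)phenyl]propan-1-one F3. The conditions of step 7 would then convert F3 into 14.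

Step 4. Demethylation of the O-methyl oxocarbenium intermediate by chloride (leading to a β-keto ester), ketene formation from the enolizable acid chloride, and hydrochlorination of the trisubstituted alkene by residual HCl may all compete with C-acylation. Fallback: build the chain by alkylation instead of acylation, setting out from 7 and returning at 9. Acetylation of 7 (acetyl chloride, pyridine, Et2O), the parent case of this acylation, would give 4,4-dimethoxybut-3-en-2-one F4. Its kinetic enolate (LiN(iPr)2, THF, −78 °C) would be alkylated at the methyl carbon with prenyl bromide to give 9, so the alkene never meets an acid chloride or HCl.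

Step 3. Conjugate addition of the liberated N,O-dimethylhydroxylamine to the terminal ynone during work-up, and base-induced epimerization of the α-silyloxy ketone, are the likely losses. Fallback: the aldehyde route, setting out from 3 and returning at 5. Reduction with iBu2AlH (THF, −78 °C) would give (2S)-2-[tert-butyl(dimethyl)silyl]oxy-3-[4-[tert-butyl(dimethyl)silyl]oxyphenyl]propanal F5. Addition of 4 would give (4S)-4-[tert-butyl(dimethyl)silyl]oxy-5-[4-[tert-butyl(dimethyl)silyl]oxyphenyl]pent-1-yn-3-ol F6 as a mixture of C3 epimers, which converge on oxidation with Dess–Martin periodinane to 5. No amine is present when the ynone forms.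

Step 7. Slow cleavage of the secondary silyl ether would prolong contact with fluoride and acetate, which allows enolization at C2 (loss of configuration) or an enediol shift of the α-ketol. Fallback: two chemoselective stages in place of one global operation, setting out from 13 and returning at 14. Aqueous HF in MeCN (acidic, non-enolizing) would remove the secondary silyl group first to give (2S)-3-[4-[tert-butyl(dimethyl)silyl]oxyphenyl]-2-hydroxy-1-[4-hydroxy-2-methoxy-5-(3-methylbut-2-enyl)phenyl]propan-1-one F7. KHF2 in MeOH at rt, which is selective for phenolic silyl ethers and nearly neutral, would then give 14.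

## Further compounds

F1 | step 6 | 4-bromo-5-methoxy-2-(3-methylbut-2-enyl)phenol | COc1cc(O)c(CC=C(C)C)cc1Br
F2 | step 6 | tert-butyl-[4-bromo-5-methoxy-2-(3-methylbut-2-enyl)phenoxy]dimethylsilane | COc1cc(O[Si](C)(C)C(C)(C)C)c(CC=C(C)C)cc1Br
F3 | step 6 | (2S)-2-[tert-butyl(dimethyl)silyl]oxy-3-[4-[tert-butyl(dimethyl)silyl]oxyphenyl]-1-[4-[tert-butyl(dimethyl)silyl]oxy-2-methoxy-5-(3-methylbut-2-enyl)phenyl]propan-1-one | COc1cc(O[Si](C)(C)C(C)(C)C)c(CC=C(C)C)cc1C(=O)[C@@H](O[Si](C)(C)C(C)(C)C)Cc1ccc(O[Si](C)(C)C(C)(C)C)cc1
F4 | step 4 | 4,4-dimethoxybut-3-en-2-one | CC(=O)C=C(OC)OC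
F5 | step 3 | (2S)-2-[tert-butyl(dimethyl)silyl]oxy-3-[4-[tert-butyl(dimethyl)silyl]oxyphenyl]propanal | O=C[C@@H](O[Si](C)(C)C(C)(C)C)Cc1ccc(O[Si](C)(C)C(C)(C)C)cc1
F6 | step 3 | (4S)-4-[tert-butyl(dimethyl)silyl]oxy-5-[4-[tert-butyl(dimethyl)silyl]oxyphenyl]pent-1-yn-3-ol (both C3 epimers) | C#CC(O)[C@@H](O[Si](C)(C)C(C)(C)C)Cc1ccc(O[Si](C)(C)C(C)(C)C)cc1
F7 | step 7 | (2S)-3-[4-[tert-butyl(dimethyl)silyl]oxyphenyl]-2-hydroxy-1-[4-hydroxy-2-methoxy-5-(3-methylbut-2-enyl)phenyl]propan-1-one | COc1cc(O)c(CC=C(C)C)cc1C(=O)[C@@H](O)Cc1ccc(O[Si](C)(C)C(C)(C)C)cc1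
A1 | alternative 1 | 1-bromo-2-methoxy-4-(methoxymethoxy)-5-(3-methylbut-2-enyl)benzene | COCOc1cc(OC)c(Br)cc1CC=C(C)C
A2 | alternative 1 | (2S)-2-[tert-butyl(dimethyl)silyl]oxy-3-[4-[tert-butyl(dimethyl)silyl]oxyphenyl]-1-[2-methoxy-4-(methoxymethoxy)-5-(3-methylbut-2-enyl)phenyl]propan-1-one | COCOc1cc(OC)c(cc1CC=C(C)C)C(=O)[C@@H](O[Si](C)(C)C(C)(C)C)Cc1ccc(O[Si](C)(C)C(C)(C)C)cc1
A3 | alternative 2 | 1-[4-[tert-butyl(dimethyl)silyl]oxy-2-methoxy-5-(3-methylbut-2-enyl)phenyl]-3-[4-[tert-butyl(dimethyl)silyl]oxyphenyl]propan-1-one | COc1cc(O[Si](C)(C)C(C)(C)C)c(CC=C(C)C)cc1C(=O)CCc1ccc(O[Si](C)(C)C(C)(C)C)cc1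
A4 | alternative 2 | (Z)-trimethylsilyl enol ether of A3, [(Z)-1-[4-[tert-butyl(dimethyl)silyl]oxy-2-methoxy-5-(3-methylbut-2-enyl)phenyl]-3-[4-[tert-butyl(dimethyl)silyl]oxyphenyl]prop-1-enoxy]trimethylsilane | COc1cc(O[Si](C)(C)C(C)(C)C)c(CC=C(C)C)cc1/C(O[Si](C)(C)C)=C/Cc1ccc(O[Si](C)(C)C(C)(C)C)cc1
A5 | alternative 3 | (2S,6E)-2-[tert-butyl(dimethyl)silyl]oxy-1-[4-[tert-butyl(dimethyl)silyl]oxyphenyl]-4-diazo-10-methylundeca-6,9-diene-3,5-dione | CC(C)=CC/C=C/C(=O)C(=[N+]=[N-])C(=O)[C@@H](O[Si](C)(C)C(C)(C)C)Cc1ccc(O[Si](C)(C)C(C)(C)C)cc1
A6 | alternative 3 | (3E)-2-[(2S)-2-[tert-butyl(dimethyl)silyl]oxy-3-[4-[tert-butyl(dimethyl)silyl]oxyphenyl]propanoyl]-7-methylocta-1,3,6-trien-1-one (acyl(vinyl)ketene) | CC(C)=CC/C=C/C(=C=O)C(=O)[C@@H](O[Si](C)(C)C(C)(C)C)Cc1ccc(O[Si](C)(C)C(C)(C)C)cc1
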